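**Assumption:** the SMILES is read as the 29-membered lactone C28H54O2 (carbonyl carbon, 27 CH2, ring oxygen). It has no stereocentre, so it is a single achiral compound and nothing stereochemical has to be set.

## Retrosynthetic overview

1. Target 8 has one ring. It is closed in the last step by forming the lactone C(=O)–O bond.
2. The ring-closing precursor is the symmetric octacosane-1,28-diol 5. One terminus is oxidised and acylates the other in the same catalytic event (dehydrogenative macrolactonisation, proposed new).
3. Diol 5 is cut at its central C14–C15 bond: Kolbe dimerisation of two molecules of 15-hydroxypentadecanoic acid 3 (2 × C14 after loss of CO2).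
4. Acid 3 comes from saponification of the bulk fragrance lactone ω-pentadecalactone 1.

## Route

**Step 1**
Reactants: 1 ω-pentadecalactone (15-pentadecanolide, oxacyclohexadecan-2-one)
Product: 3 15-hydroxypentadecanoic acid, via potassium 15-hydroxypentadecanoate 2 (not isolated)
Conditions: KOH (1.5 equiv), MeOH/H2O 9:1, reflux, 2 h; then 2 M HCl, 0 °C, pH 2, filter and dry below 40 °C
Reagents that add atoms: potassium hydroxide, [K+].[OH-]
Why: Saponification (BAc2 ester hydrolysis) of an unstrained macrolactone is fast and made irreversible by formation of carboxylate 2, and cold acidification precipitates the hydroxy acid without re-esterification; no stereocentre is involved.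

**Step 2**
Reactants: 3 15-hydroxypentadecanoic acid (two molecules per molecule of product)
Product: 5 octacosane-1,28-diol, via 14-hydroxytetradecyl radical 4 (not isolated)
Conditions: KOH (0.1 equiv), MeOH (0.3 M), Pt anode/Pt cathode, undivided cell, 0.2 A cm⁻², 50 °C, periodic polarity reversal, about 1.3 F mol⁻¹ (until pH 8–9); cool, filter, recrystallise from toluene/EtOH
Reagents that add atoms: 15-hydroxypentadecanoic acid (the second molecule of 3), OC(=O)CCCCCCCCCCCCCCO
Why: Kolbe electrolysis: the supporting electrolyte is the potassium carboxylate of 3 (the same salt as 2, held at about 10% and re-formed at the cathode), which is oxidised at Pt at high current density and loses CO2 to give the primary radical 4, and two such radicals from two molecules of 3 dimerise at the electrode surface to form the central C14–C15 bond; the carboxylate layer on the anode shields the remote primary OH (as it shields the methanol solvent) from oxidation, and the C28 diol crystallises from methanol away from the monomeric by-products.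

**Step 3**
Reactants: 5 octacosane-1,28-diol
Product: 8 octacosanolide, via 28-hydroxyoctacosanal 6 (not isolated), via oxacyclononacosan-2-ol 7 (not isolated)
Conditions: dearomatised Ru–PNN pincer hydride [RuH(CO)(PNN*)] (Milstein type, 5 mol%), rigorously dried and degassed PhMe, reflux, slow Ar sweep; solid 5 leached in from a Soxhlet thimble over about 36 h (final ≤2 mM), then 12 h; silica plug
Reagents that add atoms: none
Why: Proposed new method: acceptorless dehydrogenative macrolactonisation of an α,ω-diol. The Ru–PNN complex adds one O–H across its dearomatised arm and β-hydride eliminates to give hydroxy aldehyde 6 and Ru–H2. Aldehyde 6 closes reversibly on its own distal OH to the strain-free 29-membered lactol 7; the estimated effective molarity (about 10⁻² M) exceeds the ≤2 mM standing OH concentration, so ring closure beats chain growth. Lactol 7 is dehydrogenated essentially irreversibly to ester 8, which forms the ring C–O bond and desymmetrises the two identical termini in one event. Chains oxidised at both ends are isomers of 8 and should be returned to the cycle by the Ru hydride (transfer hydrogenation/Tishchenko manifold), so the lactone is expected to be the only sink, and no stereocentre is created. Closest known chemistry: Ru-pincer acceptorless dehydrogenative lactonisation of 1,4- and 1,5-diols, and dehydrogenative ester and polyester formation from primary alcohols and longer diols; not shown for macrocyclic rings.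

## Compound list

1 | ω-pentadecalactone (oxacyclohexadecan-2-one) | O=C1CCCCCCCCCCCCCCO1 | starting material
2 | potassium 15-hydroxypentadecanoate | [K+].[O-]C(=O)CCCCCCCCCCCCCCO | intermediate (not isolated)
3 | 15-hydroxypentadecanoic acid | OC(=O)CCCCCCCCCCCCCCO | intermediate
4 | 14-hydroxytetradecyl radical (primary alkyl radical, transient) | [CH2]CCCCCCCCCCCCCO | intermediate (not isolated)
5 | octacosane-1,28-diol | OCCCCCCCCCCCCCCCCCCCCCCCCCCCCO | intermediate
6 | 28-hydroxyoctacosanal | O=CCCCCCCCCCCCCCCCCCCCCCCCCCCCO | intermediate (not isolated)
7 | oxacyclononacosan-2-ol (macrocyclic lactol, racemic, transient) | OC1CCCCCCCCCCCCCCCCCCCCCCCCCCCO1 | intermediate (not isolated)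
8 | octacosanolide (oxacyclononacosan-2-one) | O=C1CCCCCCCCCCCCCCCCCCCCCCCCCCCO1 | target

## Step count and risks

Total step count: 3. Longest linear sequence: 3.

Steps most likely to fail, most risky first:

**Step 3 (proposed new step).** The risks are slow turnover and catalyst death at high dilution, linear oligoesters, and aldehyde side reactions (aldol, decarbonylation that poisons Ru). The fallback uses known chemistry, sets out from 5 and comes back at 8. Diol 5 is heated with 48% aqueous HBr in toluene at reflux, which monobrominates α,ω-diols selectively, to give 28-bromooctacosan-1-ol F1. Oxidation with catalytic TEMPO and PhI(OAc)2 in warm CH2Cl2–MeCN–H2O gives 28-bromooctacosanoic acid F2. Slow addition of F2 to K2CO3 in DMSO at 90 °C (final ≤5 mM) closes the ring by intramolecular carboxylate SN2 displacement of bromide, again forming the lactone C–O bond, and gives 8.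

**Step 2.** The risks are anode fouling by the very insoluble C28 diol, anodic attack on the free OH, and Hofer–Moest (cation-derived) by-products. The fallback replaces the electrolysis by decarboxylative halogenation and reductive coupling; it sets out from 3 and comes back at 5. Acid 3 is acetylated (Ac2O, pyridine, aqueous work-up) to 15-acetoxypentadecanoic acid F3. Cristol–Firth Hunsdiecker bromodecarboxylation (HgO, Br2, CCl4, reflux) gives 14-bromotetradecyl acetate F4. Nickel-catalysed reductive homocoupling (NiCl2·glyme/terpyridine cat., Mn, DMF, 40 °C) gives octacosane-1,28-diyl diacetate F5. Methanolysis (K2CO3 cat., MeOH/THF) returns 5.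

**Step 1.** This is the least risky step. The failure modes are soap gels on work-up and partial self-esterification of the hydroxy acid if it is acidified or dried hot. The fallback opens the ring by transesterification instead of hydrolysis; it sets out from 1 and comes back at 3. Lactone 1 is refluxed in MeOH with catalytic NaOMe to give methyl 15-hydroxypentadecanoate F6, a neutral solid purified by crystallisation. The ester is cleaved with LiOH in THF/H2O at room temperature, and cold acidification gives 3.

## Further compounds

F1 | step 3 | 28-bromooctacosan-1-ol | OCCCCCCCCCCCCCCCCCCCCCCCCCCCCBr
F2 | step 3 | 28-bromooctacosanoic acid | OC(=O)CCCCCCCCCCCCCCCCCCCCCCCCCCCBr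
F3 | step 2 | 15-acetoxypentadecanoic acid | CC(=O)OCCCCCCCCCCCCCCC(=O)O
F4 | step 2 | 14-bromotetradecyl acetate | CC(=O)OCCCCCCCCCCCCCCBr
F5 | step 2 | octacosane-1,28-diyl diacetate | CC(=O)OCCCCCCCCCCCCCCCCCCCCCCCCCCCCOC(C)=O
F6 | step 1 | methyl 15-hydroxypentadecanoate | COC(=O)CCCCCCCCCCCCCCO
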